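**Strategy**

The dihydropyran ring is taken apart at C4a–C4 and C3–C2, so that its CH2–CH(OH) bridge (C4–C3) between aromatic C4a of ring A and the gem-dimethyl carbon C2 comes from one vinylboron unit. In an enantioselective palladium-catalysed conjunctive cross-coupling, the aryl carbon of a 3'-bromoacetophenone bonds to the vinyl CH2 while an isopropenyl group shifts from boron to the neighbouring carbon; both bonds and the C3 stereocentre form together, and boron is then oxidised to the C3 hydroxyl. The precursor is an open-chain pair: a bromoarene with differentiated phenol protection and a vinyl(isopropenyl)borate. Markovnikov closure of the pyran ring, Claisen–Schmidt condensation and deprotection complete the chalcone.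

Key step: step 4

Remark on locants: primed locants refer to the acetophenone ring (C1' carries the acetyl group); chroman locants are used from compound 10 onwards.

Remark on the ligand: the antipode of the MandyPhos ligand (2,2'-bis[α-(dimethylamino)benzyl]-1,1'-bis(diphenylphosphino)ferrocene, C52H50FeN2P2) is taken that gives the (R)-boronate 8; the (Sp,Sp) antipode is assumed, and its mirror image is used if the sense of induction on this borate should prove opposite.

**Route**

Step 1
Reactants: 1 1-(2,4-dihydroxy-6-methoxyphenyl)ethan-1-one (2',4'-dihydroxy-6'-methoxyacetophenone)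
Product: 2 1-[4-(tert-butyldimethylsilyloxy)-2-hydroxy-6-methoxyphenyl]ethan-1-one
Conditions: TBSCl (1.05 equiv), imidazole, CH2Cl2, 0 °C to rt
Reagents that add atoms: tert-butyldimethylsilyl chloride, CC(C)(C)[Si](C)(C)Cl
Why: Silyl ether formation should occur only at the more acidic, unhindered C4' phenol, because the C2' hydroxyl is tied up in a hydrogen bond to the acetyl group.

Step 2
Reactants: 2 1-[4-(tert-butyldimethylsilyloxy)-2-hydroxy-6-methoxyphenyl]ethan-1-one
Product: 3 1-[3-bromo-4-(tert-butyldimethylsilyloxy)-2-hydroxy-6-methoxyphenyl]ethan-1-one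
Conditions: NBS (1.0 equiv), i-Pr2NH (cat.), CH2Cl2, 0 °C
Reagents that add atoms: N-bromosuccinimide, O=C1CCC(=O)N1Br
Why: Amine-mediated electrophilic aromatic bromination is directed ortho to the free phenol, and C3' is the only open position ortho to it, by analogy with 2'-hydroxy-4',6'-dialkoxyacetophenones, which halogenate next to the hydroxyl.

Step 3
Reactants: 3 1-[3-bromo-4-(tert-butyldimethylsilyloxy)-2-hydroxy-6-methoxyphenyl]ethan-1-one
Product: 4 1-[3-bromo-4-(tert-butyldimethylsilyloxy)-6-methoxy-2-(methoxymethoxy)phenyl]ethan-1-one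
Conditions: MOMCl (excess), i-Pr2NEt, CH2Cl2, 0 °C to 40 °C
Reagents that add atoms: chloromethyl methyl ether, COCCl
Why: O-Alkylation (MOM ether formation) under amine base caps the remaining acidic phenol before the borate chemistry and should spare the base-labile aryl silyl ether, which leaves the two oxygens flanking C3' differentiated.

Step 4
Reactants: 4 1-[3-bromo-4-(tert-butyldimethylsilyloxy)-6-methoxy-2-(methoxymethoxy)phenyl]ethan-1-one; 5 4,4,5,5-tetramethyl-2-vinyl-1,3,2-dioxaborolane (vinylB(pin)); 6 isopropenylmagnesium bromide (C3H5MgBr, solution in THF)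
Product: 9 1-{4-hydroxy-3-[(2R)-2-hydroxy-3-methylbut-3-en-1-yl]-6-methoxy-2-(methoxymethoxy)phenyl}ethan-1-one, via bis(alkenyl)borate 7 (not isolated), via allylboronate 8 (not isolated)
Conditions: 5 (1.3 equiv), 6 (1.2 equiv), NaOTf, THF, 0 °C to rt; then 4, Pd(OAc)2 (2 mol%), MandyPhos ligand C52H50FeN2P2 (2.4 mol%), THF, 60 °C; then NaOH (3 M aq), H2O2 (30%), 0 °C, Na2S2O3 quench
Reagents that add atoms: hydrogen peroxide, OO
Why: This is an enantioselective palladium-catalysed conjunctive cross-coupling of a bis(alkenyl)borate, the closest known reaction type being the coupling of vinylboron ate complexes with aryl triflates or halides to give β-substituted allylboronates: zerovalent palladium inserts into the C–Br bond of 4, the cationic arylpalladium (divalent palladium, bromide removed by NaOTf) binds the unsubstituted vinyl group of 7 and triggers an anti 1,2-shift of isopropenyl from boron to the α-carbon (C3–C2 bond), and reductive elimination from the resulting alkylpalladium forms the aryl–CH2 bond (C4a–C4). No ring is closed in this step; the pyran ring is closed in step 5. The single new stereocentre (C3) is set during the metallate shift by the chiral MandyPhos ligand on palladium, which selects the face of the vinyl group, and the C–B bond is then oxidised to C–OH with retention to give the (R)-alcohol. The step needs chemoselectivity between the two alkenyl groups on boron, secured because the unsubstituted vinyl group binds palladium while the α-substituted isopropenyl group migrates, and it needs conjunctive coupling to outrun direct Suzuki-type transfer, secured by the bidentate ligand and halide scavenging. The site on ring A is fixed by the C–Br bond, and the alkaline peroxide also cleaves the aryl silyl ether, so that only the C4' phenol is free next to the MOM-capped C2' oxygen; peroxide is kept cold and quenched early to avoid Dakin-type oxidation of the hindered ketone.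

Step 5
Reactants: 9 1-{4-hydroxy-3-[(2R)-2-hydroxy-3-methylbut-3-en-1-yl]-6-methoxy-2-(methoxymethoxy)phenyl}ethan-1-one
Product: 10 1-[(3R)-3-hydroxy-7-methoxy-5-(methoxymethoxy)-2,2-dimethyl-3,4-dihydro-2H-chromen-6-yl]ethan-1-one
Conditions: Co(salen) complex C36H52CoN2O2 (divalent cobalt, 5 mol%), N-fluoro-2,4,6-trimethylpyridinium triflate, PhSiH3, PhCF3, rt
Reagents that add atoms: none
Why: Cobalt hydride hydrogen-atom transfer to the 1,1-disubstituted alkene gives the tertiary C2 radical, which after radical–polar crossover is trapped by the only free phenol oxygen in a 6-exo Markovnikov closure (intramolecular hydroalkoxylation), leaving C3 untouched and giving no regioisomeric ring because the other flanking oxygen carries MOM.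

Step 6
Reactants: 10 1-[(3R)-3-hydroxy-7-methoxy-5-(methoxymethoxy)-2,2-dimethyl-3,4-dihydro-2H-chromen-6-yl]ethan-1-one; 11 4-(methoxymethoxy)benzaldehyde
Product: 12 (E)-1-[(3R)-3-hydroxy-7-methoxy-5-(methoxymethoxy)-2,2-dimethyl-3,4-dihydro-2H-chromen-6-yl]-3-[4-(methoxymethoxy)phenyl]prop-2-en-1-one
Conditions: KOH (aq), EtOH, rt
Reagents that add atoms: none
Why: Claisen–Schmidt aldol condensation of the methyl ketone enolate with the non-enolisable aldehyde, followed by E1cB dehydration, should give the thermodynamically favoured (E)-enone, with the MOM ethers, the chroman ether and the secondary alcohol stable to hydroxide.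

Step 7
Reactants: 12 (E)-1-[(3R)-3-hydroxy-7-methoxy-5-(methoxymethoxy)-2,2-dimethyl-3,4-dihydro-2H-chromen-6-yl]-3-[4-(methoxymethoxy)phenyl]prop-2-en-1-one
Product: 13 (E)-1-[(3R)-3,5-dihydroxy-7-methoxy-2,2-dimethyl-3,4-dihydro-2H-chromen-6-yl]-3-(4-hydroxyphenyl)prop-2-en-1-one (CNP0131483.1)
Conditions: HCl (aq, conc.), MeOH, rt
Reagents that add atoms: none
Why: Acid-catalysed acetal exchange with methanol cleaves both aryl MOM ethers, while the chromanol, the aryl methyl ether, the C3 stereocentre and the (E)-enone should be unaffected at room temperature.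

**Compound list**

1 | 1-(2,4-dihydroxy-6-methoxyphenyl)ethan-1-one | CC(=O)c1c(O)cc(O)cc1OC | starting material
2 | 1-[4-(tert-butyldimethylsilyloxy)-2-hydroxy-6-methoxyphenyl]ethan-1-one | CC(=O)c1c(O)cc(O[Si](C)(C)C(C)(C)C)cc1OC | intermediate
3 | 1-[3-bromo-4-(tert-butyldimethylsilyloxy)-2-hydroxy-6-methoxyphenyl]ethan-1-one | CC(=O)c1c(O)c(Br)c(O[Si](C)(C)C(C)(C)C)cc1OC | intermediate
4 | 1-[3-bromo-4-(tert-butyldimethylsilyloxy)-6-methoxy-2-(methoxymethoxy)phenyl]ethan-1-one | CC(=O)c1c(OCOC)c(Br)c(O[Si](C)(C)C(C)(C)C)cc1OC | intermediate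
5 | 4,4,5,5-tetramethyl-2-vinyl-1,3,2-dioxaborolane | C=CB1OC(C)(C)C(C)(C)O1 | starting material
6 | isopropenylmagnesium bromide | CC(=C)[Mg]Br | starting material
7 | bromomagnesium isopropenyl(pinacolato)vinylborate | C=C[B-]1(C(C)=C)OC(C)(C)C(C)(C)O1.[Mg+]Br | intermediate
8 | 1-{4-(tert-butyldimethylsilyloxy)-6-methoxy-2-(methoxymethoxy)-3-[(2R)-3-methyl-2-(4,4,5,5-tetramethyl-1,3,2-dioxaborolan-2-yl)but-3-en-1-yl]phenyl}ethan-1-one | CC(=O)c1c(OCOC)c(C[C@@H](B2OC(C)(C)C(C)(C)O2)C(C)=C)c(O[Si](C)(C)C(C)(C)C)cc1OC | intermediate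
9 | 1-{4-hydroxy-3-[(2R)-2-hydroxy-3-methylbut-3-en-1-yl]-6-methoxy-2-(methoxymethoxy)phenyl}ethan-1-one | CC(=O)c1c(OCOC)c(C[C@@H](O)C(C)=C)c(O)cc1OC | intermediate
10 | 1-[(3R)-3-hydroxy-7-methoxy-5-(methoxymethoxy)-2,2-dimethyl-3,4-dihydro-2H-chromen-6-yl]ethan-1-one | CC(=O)c1c(OC)cc2c(c1OCOC)C[C@@H](O)C(C)(C)O2 | intermediate
11 | 4-(methoxymethoxy)benzaldehyde | COCOc1ccc(C=O)cc1 | starting material
12 | (E)-1-[(3R)-3-hydroxy-7-methoxy-5-(methoxymethoxy)-2,2-dimethyl-3,4-dihydro-2H-chromen-6-yl]-3-[4-(methoxymethoxy)phenyl]prop-2-en-1-one | COc1cc2c(c(OCOC)c1C(=O)/C=C/c1ccc(OCOC)cc1)C[C@@H](O)C(C)(C)O2 | intermediate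
13 | (E)-1-[(3R)-3,5-dihydroxy-7-methoxy-2,2-dimethyl-3,4-dihydro-2H-chromen-6-yl]-3-(4-hydroxyphenyl)prop-2-en-1-one | COc1cc2c(c(O)c1C(=O)/C=C/c1ccc(O)cc1)C[C@@H](O)C(C)(C)O2 | target

**Step count**

Total steps: 7. Longest linear sequence: 7 (1 to 13).

**Steps most likely to fail**

Step 4. At the doubly ortho-substituted arylpalladium, alkene binding and the boron-to-carbon shift may be slower than direct transfer of an alkenyl group to palladium (Suzuki-type coupling), or enantiofacial control may be lost. The fallback sets out from 4 and rejoins the route at 10, with the C3 stereocentre set by a salen catalyst instead. Stille coupling of 4 with tributyl(3-methylbut-2-enyl)stannane (Pd(PPh3)4, CsF, DMF, 90 °C) should give 1-[4-(tert-butyldimethylsilyloxy)-6-methoxy-2-(methoxymethoxy)-3-(3-methylbut-2-en-1-yl)phenyl]ethan-1-one F1. Desilylation (TBAF, AcOH, THF) gives 1-[4-hydroxy-6-methoxy-2-(methoxymethoxy)-3-(3-methylbut-2-en-1-yl)phenyl]ethan-1-one F2. Oxidative cyclisation with DDQ (dioxane, reflux) through the only free phenol gives 1-[7-methoxy-5-(methoxymethoxy)-2,2-dimethyl-2H-chromen-6-yl]ethan-1-one F3. Jacobsen epoxidation ((R,R)-Mn(salen)Cl, C36H52ClMnN2O2, trivalent manganese; NaOCl, 4-phenylpyridine N-oxide, CH2Cl2, 0 °C) should give 1-[(3R,4R)-3,4-epoxy-7-methoxy-5-(methoxymethoxy)-2,2-dimethylchroman-6-yl]ethan-1-one F4. Hydrogenolysis of its benzylic C4–O bond (H2, Pd/C, EtOAc) then gives 10.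

Step 5. After hydrogen-atom transfer, the electrophilic C2 centre may be captured by the neighbouring C3 hydroxyl (oxirane closure) or quenched by a 1,2-hydride shift, or the cobalt hydride may isomerise the allylic alcohol to a ketone. The fallback sets out from 9 and rejoins at 10. Selenoetherification (N-(phenylseleno)phthalimide, cat. camphorsulfonic acid, CH2Cl2, 0 °C) should close the ring in the Markovnikov sense through the free phenol to give 1-[(3R)-3-hydroxy-7-methoxy-5-(methoxymethoxy)-2-methyl-2-(phenylselanylmethyl)chroman-6-yl]ethan-1-one F5 (both C2 epimers). Radical deselenation (Bu3SnH, AIBN, toluene, 80 °C) turns the CH2SePh group into the second methyl group and gives 10.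

Step 2. Regiocontrol in the aromatic substitution may be lost, through attack para to the hydroxyl at C5' or double bromination. The fallback sets out from 1 and rejoins at 9; it places the halogen before any protection, under phenoxide control, at the carbon between the two free oxygens. Iodination of 1 (I2, KI, aq NH3, 0 °C) should give 1-(2,4-dihydroxy-3-iodo-6-methoxyphenyl)ethan-1-one F6. Silylation as in step 1 gives 1-[4-(tert-butyldimethylsilyloxy)-2-hydroxy-3-iodo-6-methoxyphenyl]ethan-1-one F7. MOM protection as in step 3 gives 1-[4-(tert-butyldimethylsilyloxy)-3-iodo-6-methoxy-2-(methoxymethoxy)phenyl]ethan-1-one F8. F8 then takes the place of 4 in step 4 (same borate 7 and boronate 8, with a larger excess of NaOTf because iodide binds palladium more strongly) and gives 9.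

Further compounds
F1 | step 4 | 1-[4-(tert-butyldimethylsilyloxy)-6-methoxy-2-(methoxymethoxy)-3-(3-methylbut-2-en-1-yl)phenyl]ethan-1-one | CC(=O)c1c(OCOC)c(CC=C(C)C)c(O[Si](C)(C)C(C)(C)C)cc1OC
F2 | step 4 | 1-[4-hydroxy-6-methoxy-2-(methoxymethoxy)-3-(3-methylbut-2-en-1-yl)phenyl]ethan-1-one | CC(=O)c1c(OCOC)c(CC=C(C)C)c(O)cc1OC
F3 | step 4 | 1-[7-methoxy-5-(methoxymethoxy)-2,2-dimethyl-2H-chromen-6-yl]ethan-1-one | CC(=O)c1c(OC)cc2c(c1OCOC)C=CC(C)(C)O2
F4 | step 4 | 1-[(3R,4R)-3,4-epoxy-7-methoxy-5-(methoxymethoxy)-2,2-dimethylchroman-6-yl]ethan-1-one | CC(=O)c1c(OC)cc2c(c1OCOC)[C@H]3O[C@H]3C(C)(C)O2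
F5 | step 5 | 1-[(3R)-3-hydroxy-7-methoxy-5-(methoxymethoxy)-2-methyl-2-(phenylselanylmethyl)chroman-6-yl]ethan-1-one (both C2 epimers) | CC(=O)c1c(OC)cc2c(c1OCOC)C[C@@H](O)C(C)(C[Se]c1ccccc1)O2
F6 | step 2 | 1-(2,4-dihydroxy-3-iodo-6-methoxyphenyl)ethan-1-one | CC(=O)c1c(O)c(I)c(O)cc1OC
F7 | step 2 | 1-[4-(tert-butyldimethylsilyloxy)-2-hydroxy-3-iodo-6-methoxyphenyl]ethan-1-one | CC(=O)c1c(O)c(I)c(O[Si](C)(C)C(C)(C)C)cc1OC
F8 | step 2 | 1-[4-(tert-butyldimethylsilyloxy)-3-iodo-6-methoxy-2-(methoxymethoxy)phenyl]ethan-1-one | CC(=O)c1c(OCOC)c(I)c(O[Si](C)(C)C(C)(C)C)cc1OC
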